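**Retrosynthetic overview**
- The acid comes from its tert-butyl ester; the E-enoate is made by Wittig olefination of an α-acetoxy ketone side chain.
- That ketone and the ring enone are unmasked from one cyclic ketal; the C9–C11 bond is formed by a hetero-Diels–Alder reaction of a Birch-derived enol ether with a vinyl ketone, and the C1 oxygen is removed while the ketal protects the other carbonyls.
- Key step: enantioselective Birch reductive methylation of 7-methoxy-4,4-dimethyl-1-tetralone. It breaks the arene and sets the quaternary C10, the C8 enol ether and the C5=C6 alkene in one operation; C5 and C9 then settle thermodynamically.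
- Ring order: ring A is closed first on anisole (Friedel–Crafts alkylation, then acylation); ring B is the dearomatised anisole ring.

Assumption: positions are given in labdane numbering (C1–C10 decalin, C11–C16 side chain), and the catalyst antipode that gives the 8aS ketone in step 2 must be fixed by one screening run.

**Step 1**
Reactants: 1 anisole; 2 5,5-dimethyldihydrofuran-2(3H)-one
Product: 4 7-methoxy-4,4-dimethyl-3,4-dihydronaphthalen-1(2H)-one, via 4-(4-methoxyphenyl)-4-methylpentanoic acid 3 (not isolated)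
Conditions: MsOH, 40 °C; then P2O5, 60 °C
Reagents that add atoms: none
Why: In MsOH the lactone ionises to the tertiary cation, which alkylates anisole para to OMe (Friedel–Crafts alkylation); once P2O5 turns the medium into Eaton's reagent, acid 3 closes by intramolecular Friedel–Crafts acylation ortho to the alkyl arm, and no stereocentre is formed.

**Step 2**
Reactants: 4 7-methoxy-4,4-dimethyl-3,4-dihydronaphthalen-1(2H)-one
Product: 7 (8aS)-7-methoxy-4,4,8a-trimethyl-3,4,6,8a-tetrahydronaphthalen-1(2H)-one, via potassium dienolate 5 (not isolated), via tributylstannyl dienolate 6 (not isolated)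
Conditions: K, t-BuOH (1 equiv), NH3/THF, −78 °C; NH3 off; Bu3SnCl (2 equiv), THF, 0 °C; (salen)CrCl (10 mol %, whichever enantiomer leads to the 8aS ketone), MeI, PhH, 0 °C
Reagents that add atoms: iodomethane, CI
Why: Proposed new method: Birch reduction of the aryl ketone (two electrons, one proton at the para carbon C7) gives the cross-conjugated dienolate 5; after K→Sn exchange this is a tetrasubstituted cyclic tributyltin enolate of the kind that Cr(salen)Cl alkylates enantioselectively, so C-methylation at the ipso carbon, with the catalyst distinguishing the gem-dimethyl-bearing C5 arm from the C9 arm, should set the quaternary C10 as 8aS; the closest known reaction types are the Birch reductive methylation of 1-tetralones and the Cr(salen)Cl-catalysed alkylation of tributyltin enolates of α-substituted cyclic ketones.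

**Step 3**
Reactants: 8 but-2-yne-1,4-diyl diacetate
Product: 10 2-oxobut-3-en-1-yl acetate, via 2-oxobutane-1,4-diyl diacetate 9 (not isolated)
Conditions: Ph3PAuCl/AgOTf (2 mol %), H2O, dioxane, 60 °C; then Et3N, CH2Cl2, 0 °C
Reagents that add atoms: water, O
Why: Acetate-assisted gold-catalysed hydration of the symmetrical alkyne gives ketone 9, whose β-acetoxy group leaves by E1cB elimination to give the vinyl ketone; no stereocentre is formed.

**Step 4**
Reactants: 7 (8aS)-7-methoxy-4,4,8a-trimethyl-3,4,6,8a-tetrahydronaphthalen-1(2H)-one; 10 2-oxobut-3-en-1-yl acetate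
Product: 11 [(10aS)-4a-methoxy-7,7,10a-trimethyl-10-oxo-4a,5,7,8,9,10,10a,10b-octahydro-1H-benzo[f]chromen-3-yl]methyl acetate (pyran O joins the ketal carbon C8 to C13; mixture at C4a/C10b)
Conditions: Yb(fod)3 (5 mol %), BHT, ClCH2CH2Cl, 50 °C
Reagents that add atoms: none
Why: Inverse-electron-demand hetero-Diels–Alder reaction of the enol ether with the 1-oxadiene forms the C9–C11 bond regiospecifically and masks both the C8 and C13 carbonyls as one cyclic ketal; the two new centres are erased in step 5, so their configuration does not matter.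

**Step 5**
Reactants: 11 [(10aS)-4a-methoxy-7,7,10a-trimethyl-10-oxo-4a,5,7,8,9,10,10a,10b-octahydro-1H-benzo[f]chromen-3-yl]methyl acetate
Product: 13 (1S,4aR,8aR)-1-(4-hydroxy-3-oxobutyl)-5,5,8a-trimethyl-4a,5,6,7,8,8a-hexahydronaphthalen-2(1H)-one, via deoxygenated hydroxy ketal 12 (not isolated)
Conditions: N2H4·H2O, diethylene glycol, 130 °C; KOt-Bu, DMSO, 25 °C; then 2 M HCl, THF, 50 °C
Reagents that add atoms: water, O
Why: Wolff–Kishner reduction (Cram modification) removes the hindered C1 carbonyl while the other carbonyls sit in the base-stable ketal and hydrazine cleaves the acetate; aqueous acid then opens the ketal, moves the C5=C6 bond into conjugation through the dienol, and equilibrates C5 and C9 to the trans-fused ring with equatorial side chain (4aR, 1S).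

**Step 6**
Reactants: 13 (1S,4aR,8aR)-1-(4-hydroxy-3-oxobutyl)-5,5,8a-trimethyl-4a,5,6,7,8,8a-hexahydronaphthalen-2(1H)-one
Product: 14 2-oxo-4-[(1S,4aR,8aR)-5,5,8a-trimethyl-2-oxo-1,2,4a,5,6,7,8,8a-octahydronaphthalen-1-yl]butyl acetate
Conditions: Ac2O, pyridine, DMAP (cat.), CH2Cl2, 0 °C
Reagents that add atoms: acetic anhydride, CC(=O)OC(C)=O
Why: DMAP-catalysed O-acylation of the primary alcohol; no stereocentre is touched.

**Step 7**
Reactants: 14 2-oxo-4-[(1S,4aR,8aR)-5,5,8a-trimethyl-2-oxo-1,2,4a,5,6,7,8,8a-octahydronaphthalen-1-yl]butyl acetate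
Product: 15 tert-butyl (2E)-4-acetoxy-3-{2-[(1S,4aR,8aR)-5,5,8a-trimethyl-2-oxo-1,2,4a,5,6,7,8,8a-octahydronaphthalen-1-yl]ethyl}but-2-enoate
Conditions: Ph3P=CHCO2t-Bu, PhMe, 80 °C
Reagents that add atoms: tert-butyl (triphenylphosphoranylidene)acetate, CC(C)(C)OC(=O)C=P(c1ccccc1)(c1ccccc1)c1ccccc1
Why: Wittig olefination with a stabilised ylide attacks only the unhindered α-acetoxy ketone and is expected to place the ester trans to the oxygen-bearing CH2 (E), the usual outcome for α-acyloxy ketones; the minor Z isomer is removed by chromatography.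

**Step 8**
Reactants: 15 tert-butyl (2E)-4-acetoxy-3-{2-[(1S,4aR,8aR)-5,5,8a-trimethyl-2-oxo-1,2,4a,5,6,7,8,8a-octahydronaphthalen-1-yl]ethyl}but-2-enoate
Product: 16 (2E)-4-acetoxy-3-{2-[(1S,4aR,8aR)-5,5,8a-trimethyl-2-oxo-1,2,4a,5,6,7,8,8a-octahydronaphthalen-1-yl]ethyl}but-2-enoic acid
Conditions: TFA, CH2Cl2, 0 → 23 °C
Reagents that add atoms: none
Why: Acidolysis of the tert-butyl ester (E1 loss of isobutene) leaves the primary allylic acetate, the enone and the alkene geometry untouched.

**Compound list**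
1 | anisole | COc1ccccc1 | starting material
2 | 5,5-dimethyldihydrofuran-2(3H)-one | CC1(C)CCC(=O)O1 | starting material
3 | 4-(4-methoxyphenyl)-4-methylpentanoic acid | COc1ccc(cc1)C(C)(C)CCC(=O)O | intermediate (not isolated)
4 | 7-methoxy-4,4-dimethyl-3,4-dihydronaphthalen-1(2H)-one | COc1ccc2c(c1)C(=O)CCC2(C)C | intermediate
5 | potassium 7-methoxy-4,4-dimethyl-2,3,4,6-tetrahydronaphthalen-1-olate | [K+].[O-]C1=C2C=C(OC)CC=C2C(C)(C)CC1 | intermediate (not isolated)
6 | tributyl[(7-methoxy-4,4-dimethyl-2,3,4,6-tetrahydronaphthalen-1-yl)oxy]stannane | CCCC[Sn](CCCC)(CCCC)OC1=C2C=C(OC)CC=C2C(C)(C)CC1 | intermediate (not isolated)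
7 | (8aS)-7-methoxy-4,4,8a-trimethyl-3,4,6,8a-tetrahydronaphthalen-1(2H)-one | C1=C(OC)CC=C2C(C)(C)CCC(=O)[C@@]12C | intermediate
8 | but-2-yne-1,4-diyl diacetate | CC(=O)OCC#CCOC(C)=O | starting material
9 | 2-oxobutane-1,4-diyl diacetate | CC(=O)OCC(=O)CCOC(C)=O | intermediate (not isolated)
10 | 2-oxobut-3-en-1-yl acetate | C=CC(=O)COC(C)=O | intermediate
11 | [(10aS)-4a-methoxy-7,7,10a-trimethyl-10-oxo-4a,5,7,8,9,10,10a,10b-octahydro-1H-benzo[f]chromen-3-yl]methyl acetate (mixture at C4a/C10b) | C1(CC=C(COC(C)=O)O3)C3(OC)CC=C2C(C)(C)CCC(=O)[C@@]12C | intermediate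
12 | [(10aS)-4a-methoxy-7,7,10a-trimethyl-4a,5,7,8,9,10,10a,10b-octahydro-1H-benzo[f]chromen-3-yl]methanol (mixture at C4a/C10b) | C1(CC=C(CO)O3)C3(OC)CC=C2C(C)(C)CCC[C@@]12C | intermediate (not isolated)
13 | (1S,4aR,8aR)-1-(4-hydroxy-3-oxobutyl)-5,5,8a-trimethyl-4a,5,6,7,8,8a-hexahydronaphthalen-2(1H)-one | OCC(=O)CC[C@@H]1C(=O)C=C[C@@H]2C(C)(C)CCC[C@@]12C | intermediate
14 | 2-oxo-4-[(1S,4aR,8aR)-5,5,8a-trimethyl-2-oxo-1,2,4a,5,6,7,8,8a-octahydronaphthalen-1-yl]butyl acetate | CC(=O)OCC(=O)CC[C@@H]1C(=O)C=C[C@@H]2C(C)(C)CCC[C@@]12C | intermediate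
15 | tert-butyl (2E)-4-acetoxy-3-{2-[(1S,4aR,8aR)-5,5,8a-trimethyl-2-oxo-1,2,4a,5,6,7,8,8a-octahydronaphthalen-1-yl]ethyl}but-2-enoate | CC(=O)OC/C(=C/C(=O)OC(C)(C)C)CC[C@@H]1C(=O)C=C[C@@H]2C(C)(C)CCC[C@@]12C | intermediate
16 | (2E)-4-acetoxy-3-{2-[(1S,4aR,8aR)-5,5,8a-trimethyl-2-oxo-1,2,4a,5,6,7,8,8a-octahydronaphthalen-1-yl]ethyl}but-2-enoic acid | CC(=O)OC/C(=C/C(=O)O)CC[C@@H]1C(=O)C=C[C@@H]2C(C)(C)CCC[C@@]12C | target

The quaternary carbon keeps one spatial arrangement from 7 to 16; its label changes from S (7, 11, 12) to R (13–16) only because the substituent priorities change.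

**Step count and risks**
Total step count: 8. Longest linear sequence: 7 (steps 1, 2, 4, 5, 6, 7, 8).

The three steps most likely to fail are steps 2, 4 and 7.

The enantioselective methylation in step 2 is unprecedented on a Birch-derived dienolate and may give low ee or a sluggish reaction with MeI. The fallback sets out from 4 and comes back at 7. Classical Birch reductive methylation (K, NH3, t-BuOH; LiBr; MeI) gives racemic ketone F1. Reduction with (S)-Me-CBS and catecholborane is reagent-controlled at C1 and turns the two enantiomers into diastereomers, the (1R,8aS)-carbinol F2 and the (1R,8aR)-carbinol F3, which are separated on silica. Dess–Martin oxidation of F2 returns 7.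

The cycloaddition in step 4 may stall because the enol ether carbon is next to the quaternary centre, or the skipped diene may isomerise under Lewis acid.

The Wittig reaction in step 7 may give a poor E/Z ratio, because the two ketone substituents are similar in size. The fallback sets out from 7 and comes back at 15, fixing the geometry by stereospecific cross-coupling instead of olefination. The step 4 cycloaddition run with acrolein gives methoxy ketal F4. Wolff–Kishner reduction as in step 5 gives deoxygenated ketal F5 (not isolated), and acid hydrolysis gives keto aldehyde F6. SnCl2-catalysed homologation with tert-butyl diazoacetate (Roskamp) gives β-keto ester F7. Tf2O with aqueous Me4NOH gives the non-chelated (E)-enol triflate F8, with OTf trans to the ester. Stille coupling with Bu3SnCH2OH (Pd(PPh3)4, LiCl) replaces OTf with retention to give hydroxy ester F9, and acetylation returns 15.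

**Further compounds**
F1 | step 2 | racemic 7-methoxy-4,4,8a-trimethyl-3,4,6,8a-tetrahydronaphthalen-1(2H)-one | C1=C(OC)CC=C2C(C)(C)CCC(=O)C12C
F2 | step 2 | (1R,8aS)-7-methoxy-4,4,8a-trimethyl-1,2,3,4,6,8a-hexahydronaphthalen-1-ol | C1=C(OC)CC=C2C(C)(C)CC[C@@H](O)[C@@]12C
F3 | step 2 | (1R,8aR)-7-methoxy-4,4,8a-trimethyl-1,2,3,4,6,8a-hexahydronaphthalen-1-ol | C1=C(OC)CC=C2C(C)(C)CC[C@@H](O)[C@]12C
F4 | step 7 | (10aS)-4a-methoxy-7,7,10a-trimethyl-4a,5,8,9,10a,10b-hexahydro-1H-benzo[f]chromen-10(7H)-one | C1(CC=CO3)C3(OC)CC=C2C(C)(C)CCC(=O)[C@@]12C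
F5 | step 7 | (10aS)-4a-methoxy-7,7,10a-trimethyl-4a,5,7,8,9,10,10a,10b-octahydro-1H-benzo[f]chromene | C1(CC=CO3)C3(OC)CC=C2C(C)(C)CCC[C@@]12C
F6 | step 7 | 3-[(1S,4aR,8aR)-5,5,8a-trimethyl-2-oxo-1,2,4a,5,6,7,8,8a-octahydronaphthalen-1-yl]propanal | O=CCC[C@@H]1C(=O)C=C[C@@H]2C(C)(C)CCC[C@@]12C
F7 | step 7 | tert-butyl 3-oxo-5-[(1S,4aR,8aR)-5,5,8a-trimethyl-2-oxo-1,2,4a,5,6,7,8,8a-octahydronaphthalen-1-yl]pentanoate | CC(C)(C)OC(=O)CC(=O)CC[C@@H]1C(=O)C=C[C@@H]2C(C)(C)CCC[C@@]12C
F8 | step 7 | tert-butyl (2E)-5-[(1S,4aR,8aR)-5,5,8a-trimethyl-2-oxo-1,2,4a,5,6,7,8,8a-octahydronaphthalen-1-yl]-3-{[(trifluoromethyl)sulfonyl]oxy}pent-2-enoate | CC(C)(C)OC(=O)/C=C(/OS(=O)(=O)C(F)(F)F)CC[C@@H]1C(=O)C=C[C@@H]2C(C)(C)CCC[C@@]12C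
F9 | step 7 | tert-butyl (2E)-4-hydroxy-3-{2-[(1S,4aR,8aR)-5,5,8a-trimethyl-2-oxo-1,2,4a,5,6,7,8,8a-octahydronaphthalen-1-yl]ethyl}but-2-enoate | OC/C(=C/C(=O)OC(C)(C)C)CC[C@@H]1C(=O)C=C[C@@H]2C(C)(C)CCC[C@@]12C
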